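Cembrane numbering: C1/C2 are the carbons shared by the 14-membered ring and the dihydrofuran (C2 bears O). Then come C3=C4, the C7–C8 epoxide, C11=C12, C13 and C14; outside the large ring are C15 (olefin partner of C1), C16 (OCH2) and C17 (CH2OAc).
Cuts: C17–OAc goes back to a C17 acid. C13–C14 is unravelled by a retro-Cope shift (to C11–C15) and a retro-Ireland–Claisen shift to the O–C13 bond of a 16-membered lactone. Then follow the lactone C–O, the epoxide O, C13–O, C15–C17 and O–C16 (allenol + CO), and C1–C2 (farnesal + butynylboronate).
Forward ring order: dihydrofuran (step 4), epoxide (step 7), temporary 16-membered lactone (step 9), 14-membered carbocycle last (step 10).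
Enabling feature: the 1,5-diene C11=C12–C13–C14–C1=C15 of the 14-membered ring ends on the dihydrofuran carbon C15 that carries C17. At the acid level C14 is therefore the γ-carbon of an enoate whose ester oxygen can hold C13, and two [3,3] shifts walk the allyl unit O→C15→C14.
Stereochemistry: C2 comes from a chiral-phosphoric-acid allenylboration (its C–O bond is never broken afterwards) and C7/C8 from a Shi epoxidation. The E-olefins come from (E,E)-farnesol, the E-selective SeO2 oxidation and chair-type shifts.

Key step: step 10

Remark: the facial sense of (S)-TRIP is taken over from the allylboration of aldehydes with the same acid (Si-face attack on the enal gives 2R); cembrane numbers are used in all descriptions.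

Step 1
Reactants: 1 (2E,6E)-farnesol
Product: 2 (2E,6E)-farnesal
Conditions: MnO2 (activated, excess), CH2Cl2, rt
Reagents that add atoms: none
Why: Allylic oxidation with MnO2 takes the primary allylic alcohol to the enal without touching the isolated olefins or the 2E geometry.

Step 2
Reactants: 3 prop-1-yn-1-ylmagnesium bromide; 4 2-(bromomethyl)-4,4,5,5-tetramethyl-1,3,2-dioxaborolane
Product: 6 2-(but-2-yn-1-yl)-4,4,5,5-tetramethyl-1,3,2-dioxaborolane, via bromomethyl alkynyl borate 5 (not isolated)
Conditions: THF, −78 °C to rt
Reagents that add atoms: none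
Why: Matteson homologation, in which the alkynyl Grignard reagent adds to boron and the alkynyl group of borate 5 then migrates to the CH2 carbon with loss of bromide, fixes boron on the propargylic carbon so that no allenylboronate isomer is formed.

Step 3
Reactants: 2 (2E,6E)-farnesal; 6 2-(but-2-yn-1-yl)-4,4,5,5-tetramethyl-1,3,2-dioxaborolane
Product: 8 (4R,5E,9E)-3,6,10,14-tetramethylpentadeca-1,2,5,9,13-pentaen-4-ol (allenol, C2 = R), via O-boryl allenol 7 (not isolated)
Conditions: (S)-TRIP [(S)-3,3'-bis(2,4,6-triisopropylphenyl)-1,1'-binaphthyl-2,2'-diyl hydrogen phosphate] (5 mol %), 4 Å MS, toluene, −30 °C; aq. NaHCO3 work-up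
Reagents that add atoms: none
Why: Chiral-phosphoric-acid-catalysed allenylboration (propargylboronate addition through a closed six-membered SE2' transition state) joins C1 to C2 with transposition to the 1,1-disubstituted allene, and the (S)-phosphate should expose the Si face of the enal and so set C2 as R.

Step 4
Reactants: 8 allenol
Product: 9 methyl (5R)-4-methyl-5-[(1E,5E)-2,6,10-trimethylundeca-1,5,9-trien-1-yl]-2,5-dihydrofuran-3-carboxylate
Conditions: Pd(OCOCF3)2 (5 mol %), p-benzoquinone (1.5 equiv), CO (1 atm), MeOH, 0 °C to rt
Reagents that add atoms: carbon monoxide [C-]#[O+]; methanol CO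
Why: Oxidative alkoxycarbonylative heterocyclisation, in which divalent palladium activates the terminal allene bond, the C2 hydroxyl adds 5-endo to C16, the C15 vinylpalladium species inserts CO and is cleaved by methanol, and benzoquinone regenerates the catalyst, closes the dihydrofuran with C14 and C17 in place and leaves C2 unchanged because its C–O bond is not touched.

Step 5
Reactants: 9 dihydrofuran ester
Product: 10 methyl (5R)-5-[(1E,5E,9E)-11-hydroxy-2,6,10-trimethylundeca-1,5,9-trien-1-yl]-4-methyl-2,5-dihydrofuran-3-carboxylate (C13 alcohol)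
Conditions: SeO2 (0.3 equiv), t-BuOOH (3 equiv), salicylic acid (0.1 equiv), CH2Cl2, 0 °C
Reagents that add atoms: selenium dioxide (oxygen carrier) O=[Se]=O; tert-butyl hydroperoxide (terminal oxidant) CC(C)(C)OO
Why: Catalytic SeO2/t-BuOOH allylic oxidation (ene reaction followed by a [2,3] shift) should pick the E-methyl group of the terminal isopropylidene unit, the most electron-rich and least hindered olefin, while the C14 methyl group sits on an electron-poor enoate.

Step 6
Reactants: 10 C13 alcohol
Product: 11 C13 acetate of 10
Conditions: Ac2O, pyridine, DMAP (cat), CH2Cl2, 0 °C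
Reagents that add atoms: acetic anhydride CC(=O)OC(C)=O
Why: Standard acylation, whose purpose is to turn C11=C12 into an electron-poor allylic acetate before the epoxidation.

Step 7
Reactants: 11 C13 acetate
Product: 12 (7R,8R)-7,8-epoxide of 11
Conditions: D-fructose-derived Shi ketone (0.3 equiv), Oxone (2KHSO5·KHSO4·K2SO4), K2CO3, Bu4NHSO4, MeCN–CH2(OMe)2 / aq. Na2B4O7–Na2EDTA buffer, 0 °C
Reagents that add atoms: potassium peroxymonosulfate (oxygen atom, relayed by the dioxirane) [K+].[O-]S(=O)(=O)OO
Why: Shi epoxidation, in which the dioxirane of the D-fructose-derived ketone should attack through the spiro transition state the only olefin that carries neither an allylic oxygen nor a carbonyl group (C7=C8), should give the 7R,8R trans-epoxide under catalyst control.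

Step 8
Reactants: 12 epoxy acetate ester
Product: 13 seco acid (C13–OH, C17 carboxylic acid, 2R,7R,8R)
Conditions: LiOH (5 equiv), THF–MeOH–H2O, rt to 40 °C; then 1 M HCl to pH 4, 0 °C
Reagents that add atoms: lithium hydroxide (carboxyl oxygen) [Li+].[OH-]
Why: Saponification cleaves the acetate and the methyl ester in one operation, while the trisubstituted epoxide and the C2 ether centre are inert to hydroxide at this temperature.

Step 9
Reactants: 13 seco acid
Product: 15 16-membered lactone (C17 carbonyl esterified by O–C13; 2R,7R,8R), via mixed aroyl anhydride 14 (not isolated)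
Conditions: 2-methyl-6-nitrobenzoic anhydride (1.3 equiv), DMAP (4 equiv), CH2Cl2, slow addition of 13 (final 2 mM), rt
Reagents that add atoms: 2-methyl-6-nitrobenzoic anhydride (atoms in 14 only) Cc1cccc([N+](=O)[O-])c1C(=O)OC(=O)c1c(C)cccc1[N+](=O)[O-]
Why: Shiina macrolactonisation, in which DMAP attacks mixed anhydride 14 at the less shielded enoyl carbonyl and slow addition favours closure by the primary allylic alcohol, builds the temporary 16-membered ring that places O–C13 on the C17 carbonyl.

Step 10
Reactants: 15 16-membered lactone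
Product: 19 (2R,7R,8R)-2,16:7,8-diepoxycembra-1(15),3E,11E-trien-17-oic acid, via dienyl silyl ketene acetal 16 (not isolated), via twelve-membered Claisen silyl ester 17 (not isolated), via fourteen-membered Cope silyl ester 18 (not isolated)
Conditions: LiN(iPr)2 (1.3 equiv), Me3SiCl–Et3N present from the start, THF, −78 °C to rt; solvent switch to o-xylene (salts filtered off), 140 °C; then aq. NaH2PO4
Reagents that add atoms: chlorotrimethylsilane (atoms in 16–18 only) C[Si](C)(C)Cl
Why: LiN(iPr)2 bound to the lactone carbonyl removes a proton from the C14 methyl group, which is held syn to C17 on the ring-locked C1=C15 bond, and Me3SiCl present in the flask traps the dienolate as ketene acetal 16; a first suprafacial [3,3] shift (Ireland–Claisen) over C15=C17–O–C13–C12=C11 breaks O–C13 and bonds C15 to C11 (17), and a second one (Cope) over C14=C1–C15–C11–C12=C13 breaks C15–C11 and bonds C14 to C13 (18), driven by the return of C1=C15 into conjugation with the carboxyl group and by loss of the crowded quaternary C15. The closest known reaction types are the alicyclic Ireland–Claisen four-atom ring contraction of macrolactones and the ester-dienolate Claisen–Cope γ-allylation of 3-methylbut-2-enoates, the laboratory relative of the industrial citral process. Mode of closure: the transient 12-membered ring closes by 1,6-bonding inside the lactone (16 to 12) and the 14-membered carbocycle then arises by a two-atom ring expansion (12 to 14), so both are unimolecular reorganisations of an existing ring and need no high dilution. No new stereocentre survives, since C11 and C15 of 17 are erased again, C2, C7 and C8 are spectators, and the E geometry of C11=C12 should be returned by chair transition states that keep C10 equatorial in both shifts. The step needs C14–H over C2–H deprotonation, which the carbonyl-directed syn removal, the threefold statistical weight, the hindered tertiary nature of C2–H and the internal silyl quench should secure, and it needs linear (C13) rather than branched (C11) attachment, which the double allyl inversion of two consecutive [3,3] shifts guarantees.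

Step 11
Reactants: 19 ring-contracted acid
Product: 21 (2R,7R,8R)-2,16:7,8-diepoxycembra-1(15),3E,11E-trien-17-ol, via mixed carbonic anhydride 20 (not isolated)
Conditions: i-BuOCOCl, N-methylmorpholine, THF, −15 °C; then NaBH4, THF–H2O, 0 °C
Reagents that add atoms: isobutyl chloroformate (atoms in 20 only) CC(C)COC(=O)Cl
Why: Reduction of a mixed carbonic anhydride with NaBH4 takes the hindered conjugated acid to the allylic alcohol under conditions that spare the epoxide and all olefins.

Step 12
Reactants: 21 C17 alcohol
Product: 22 lobophynin B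
Conditions: Ac2O, pyridine, DMAP (cat), CH2Cl2, 0 °C to rt
Reagents that add atoms: acetic anhydride CC(=O)OC(C)=O
Why: Standard acetylation of the primary allylic alcohol completes the target without touching any stereocentre.

Compound list
1 | (2E,6E)-farnesol | CC(C)=CCC/C(C)=C/CC/C(C)=C/CO | starting material
2 | (2E,6E)-farnesal | CC(C)=CCC/C(C)=C/CC/C(C)=C/C=O | intermediate
3 | prop-1-yn-1-ylmagnesium bromide | CC#C[Mg]Br | starting material
4 | 2-(bromomethyl)-4,4,5,5-tetramethyl-1,3,2-dioxaborolane | BrCB1OC(C)(C)C(C)(C)O1 | starting material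
5 | bromomagnesium (bromomethyl)(prop-1-ynyl)(pinacolato)borate | CC#C[B-]1(CBr)OC(C)(C)C(C)(C)O1.[Mg+]Br | intermediate
6 | 2-(but-2-yn-1-yl)-4,4,5,5-tetramethyl-1,3,2-dioxaborolane | CC#CCB1OC(C)(C)C(C)(C)O1 | intermediate
7 | O-(pinacolatoboryl) ether of allenol 8 (C2 = R) | CC(C)=CCC/C(C)=C/CC/C(C)=C/[C@H](C(C)=C=C)OB1OC(C)(C)C(C)(C)O1 | intermediate
8 | (4R,5E,9E)-3,6,10,14-tetramethylpentadeca-1,2,5,9,13-pentaen-4-ol | CC(C)=CCC/C(C)=C/CC/C(C)=C/[C@H](C(C)=C=C)O | intermediate
9 | methyl (5R)-4-methyl-5-[(1E,5E)-2,6,10-trimethylundeca-1,5,9-trien-1-yl]-2,5-dihydrofuran-3-carboxylate | CC(C)=CCC/C(C)=C/CC/C(C)=C/[C@H]1OCC(C(=O)OC)=C1C | intermediate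
10 | methyl (5R)-5-[(1E,5E,9E)-11-hydroxy-2,6,10-trimethylundeca-1,5,9-trien-1-yl]-4-methyl-2,5-dihydrofuran-3-carboxylate | OC/C(C)=C/CC/C(C)=C/CC/C(C)=C/[C@H]1OCC(C(=O)OC)=C1C | intermediate
11 | C13 acetate of 10 | CC(=O)OC/C(C)=C/CC/C(C)=C/CC/C(C)=C/[C@H]1OCC(C(=O)OC)=C1C | intermediate
12 | (2R,7R,8R)-7,8-epoxide of 11 | CC(=O)OC/C(C)=C/CC[C@@]2(C)O[C@@H]2CC/C(C)=C/[C@H]1OCC(C(=O)OC)=C1C | intermediate
13 | (2R,7R,8R)-seco acid (C13–OH, C17 acid) | OC/C(C)=C/CC[C@@]2(C)O[C@@H]2CC/C(C)=C/[C@H]1OCC(C(=O)O)=C1C | intermediate
14 | mixed anhydride of 13 and 2-methyl-6-nitrobenzoic acid | OC/C(C)=C/CC[C@@]2(C)O[C@@H]2CC/C(C)=C/[C@H]1OCC(C(=O)OC(=O)c3c(C)cccc3[N+](=O)[O-])=C1C | intermediate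
15 | (2R,7R,8R)-16-membered lactone (C17 carbonyl to O–C13, C14 methyl on C1) | O=C1OC/C(C)=C/CC[C@@]2(C)O[C@@H]2CC/C(C)=C/[C@H]3OCC1=C3C | intermediate
16 | trimethylsilyl ketene acetal of 15 with exocyclic diene C14=C1–C15=C17 (ketene acetal geometry open) | C[Si](C)(C)OC=1OC/C(C)=C/CC[C@@]2(C)O[C@@H]2CC/C(C)=C/[C@H]3OCC=1C3=C | intermediate
17 | 12-membered carbocyclic trimethylsilyl ester with C15–C11 bond, C1=C14 exo-methylene and isopropenyl on C11 (C11 and C15 transient, erased in the next shift) | C[Si](C)(C)OC(=O)C12CO[C@H](/C=C(C)/CC[C@H]3O[C@]3(C)CCC1C(C)=C)C2=C | intermediate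
18 | trimethylsilyl ester of 19 | C[Si](C)(C)OC(=O)C1=C2CC/C(C)=C/CC[C@@]3(C)O[C@@H]3CC/C(C)=C/[C@H]2OC1 | intermediate
19 | (2R,7R,8R)-2,16:7,8-diepoxycembra-1(15),3E,11E-trien-17-oic acid | OC(=O)C1=C2CC/C(C)=C/CC[C@@]3(C)O[C@@H]3CC/C(C)=C/[C@H]2OC1 | intermediate
20 | isobutyl carbonic anhydride of 19 | CC(C)COC(=O)OC(=O)C1=C2CC/C(C)=C/CC[C@@]3(C)O[C@@H]3CC/C(C)=C/[C@H]2OC1 | intermediate
21 | (2R,7R,8R)-2,16:7,8-diepoxycembra-1(15),3E,11E-trien-17-ol | OCC1=C2CC/C(C)=C/CC[C@@]3(C)O[C@@H]3CC/C(C)=C/[C@H]2OC1 | intermediate
22 | lobophynin B | CC(=O)OCC1=C2CC/C(C)=C/CC[C@@]3(C)O[C@@H]3CC/C(C)=C/[C@H]2OC1 | target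

Total step count: 12. Longest linear sequence: 11 (steps 1 and 3–12; step 2 is a one-step branch).

Steps most likely to fail

Step 10. The base may remove the C2 proton instead of a C14 proton. That would erode the C2 configuration and send the allyl unit to C2. A boat-like passage could also erode the E geometry at C11=C12.
The fallback sets out from 15 and replaces kinetic deprotonation by a photochemical hydrogen shift. Irradiation at 254 nm in Et2O with a catalytic amount of 1,2-dimethylimidazole should cause photoenolisation by a 1,5-hydrogen shift, which can only reach the C14–H bonds lying syn to the carbonyl. Ketonisation should then give the deconjugated exo-methylene lactone F1. Its C15–H, α to the carbonyl and allylic, is the only strongly acidic proton, so LiN(iPr)2/Me3SiCl at −78 °C should give the ketene acetal regiospecifically. The route is rejoined at 16.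

Step 4. The vinylpalladium intermediate may be protonated before CO inserts, or the bis-allylic alcohol may ionise under the slightly acidic methanolic conditions.
The fallback sets out from 8 and separates ring closure from carbonylation. Iodocyclisation (I2, NaHCO3, MeCN, 0 °C) should give the vinyl iodide (2R)-4-iodo-3-methyl-2-[(1E,5E)-2,6,10-trimethylundeca-1,5,9-trien-1-yl]-2,5-dihydrofuran F2. A methoxycarbonylation with zerovalent palladium formed from PdCl2(PPh3)2 (CO 1 atm, Et3N, MeOH–DMF, 60 °C) then returns to the route at 9.

Step 7. The dioxirane may also attack C3=C4 (over-oxidation). The acetate may also hydrolyse at the basic pH, which would re-activate C11=C12.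
The fallback sets out from 10 and moves the epoxidation behind the lactonisation. LiOH should give the olefinic seco acid F3. 2-Methyl-6-nitrobenzoic anhydride/DMAP under slow addition should lead through the mixed anhydride F4 to the triene lactone F5. In F5 the C13 oxygen is acylated by the ring itself and C3=C4 lies against the dihydrofuran. The same Shi epoxidation of F5 at C7=C8 returns to the route at 15 and makes steps 6 and 8 unnecessary.

Further compounds
F1 | step 10 | (2R,7R,8R)-16-membered lactone with the olefin out of conjugation (C1=C14 exo-methylene, C15–H, either C15 epimer) | O=C1OC/C(C)=C/CC[C@@]2(C)O[C@@H]2CC/C(C)=C/[C@H]3OCC1C3=C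
F2 | step 4 | (2R)-4-iodo-3-methyl-2-[(1E,5E)-2,6,10-trimethylundeca-1,5,9-trien-1-yl]-2,5-dihydrofuran | CC(C)=CCC/C(C)=C/CC/C(C)=C/[C@H]1OCC(I)=C1C
F3 | step 7 | (5R)-5-[(1E,5E,9E)-11-hydroxy-2,6,10-trimethylundeca-1,5,9-trien-1-yl]-4-methyl-2,5-dihydrofuran-3-carboxylic acid | OC/C(C)=C/CC/C(C)=C/CC/C(C)=C/[C@H]1OCC(C(=O)O)=C1C
F4 | step 7 | mixed anhydride of F3 and 2-methyl-6-nitrobenzoic acid | OC/C(C)=C/CC/C(C)=C/CC/C(C)=C/[C@H]1OCC(C(=O)OC(=O)c2c(C)cccc2[N+](=O)[O-])=C1C
F5 | step 7 | (2R)-16-membered triene lactone (15 without the epoxide oxygen, C7=C8 E) | O=C1OC/C(C)=C/CC/C(C)=C/CC/C(C)=C/[C@H]2OCC1=C2C
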